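**Plan**

1. Cuts: (i) the O–Si bond of a phenol protecting group. (ii) The tertiary alkyl C–O bond of the ester, cut together with a reconnection of the carbinol carbon C4 of the p-menth-1-ene ring to the alkene carbon C2; this leads back to a 4-silyloxy-3,5-diprenylbenzoic acid and (1S,5S)-sabinene. (iii) Ar–CO2H and the two Ar–CH2(prenyl) bonds, back to 4-iodophenol. (iv) The exocyclic C=CH2 and the two cyclopropane bonds at the CH bridgehead of sabinene, back to an acyclic epoxy-alkene made from (R)-epichlorohydrin and 2,3-dimethylbut-1-ene.
2. Enabling feature: the acyloxy group sits on a fully substituted ring carbon that is homoallylic to the trisubstituted ring alkene, O–C4–C3H2–C2H=C1(CH3). This array is the retron of a cyclopropylcarbinyl-to-homoallyl opening. The cyclohexene is therefore the perimeter of a 1-isopropylbicyclo[3.1.0]hexane whose zero-atom bridge is C4–C2.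
3. Ring order, forward: the benzene ring is bought. The three- and five-membered helper rings arise together in one carbenoid cyclopropanation. The cyclohexene arises last, when the carboxylic acid opens protonated sabinene; this one event makes the hindered ester C–O bond, the six-membered ring, the alkene position and the stereocentre.
4. Stereochemistry: the C–O centre of (R)-epichlorohydrin directs the cyclopropanation and is then oxidised away. The quaternary bridgehead set in this way is inverted by backside attack of the acid and becomes the (R) centre of the target.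

Key step: step 8

Assumption: enantiopure (1S,5S)-sabinene is not taken as a dependable article of commerce, so it is built from (R)-epichlorohydrin; step 8 uses sabinene numbering (C1 bears isopropyl, C4 the methylidene, C5 is the CH bridgehead, C6 the cyclopropane CH2).

**Step 1**
Reactants: 1 2,3-dimethylbut-1-ene; 2 (R)-epichlorohydrin
Product: 5 (2R)-1-chloro-6-methyl-5-methylideneheptan-2-ol, via 2-isopropylallyllithium 3 (not isolated), via 2-isopropylallylmagnesium bromide 4 (not isolated)
Conditions: n-BuLi, TMEDA, hexane, 0 °C to rt; MgBr2, Et2O/THF, −78 °C; 2, CuI (10 mol %), −78 to −20 °C; H2O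
Reagents that add atoms: none
Why: Allylic lithiation of a 1,1-disubstituted alkene removes a methyl hydrogen in preference to the tertiary one, the resulting 2-substituted allyl unit has two equivalent termini, and the copper-catalysed Grignard opening of epichlorohydrin at the epoxide CH2 leaves the C–O stereocentre of 2 untouched.

**Step 2**
Reactants: 5 (2R)-1-chloro-6-methyl-5-methylideneheptan-2-ol
Product: 8 (1R,2R,5S)-5-(propan-2-yl)bicyclo[3.1.0]hexan-2-ol (OH trans to the cyclopropane CH2), via (R)-epoxide 6 (not isolated), via trans-lithiated epoxide 7 (not isolated)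
Conditions: LTMP (from TMP and n-BuLi, 3.2 equiv), MTBE, 0 °C to rt; H2O
Reagents that add atoms: none
Why: The first equivalent of base closes the chlorohydrin to 6, LTMP then lithiates the epoxide CH2 trans to the chain, and carbenoid 7 adds to the tethered alkene (intramolecular cyclopropanation of an unsaturated terminal epoxide), the retained carbinol centre forcing the cyclopropane onto the ring face opposite to oxygen and so setting C1 and C5.

**Step 3**
Reactants: 8 (1R,2R,5S)-5-(propan-2-yl)bicyclo[3.1.0]hexan-2-ol
Product: 9 (1R,5S)-5-(propan-2-yl)bicyclo[3.1.0]hexan-2-one (sabina ketone)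
Conditions: TEMPO (1 mol %), KBr (10 mol %), NaOCl, NaHCO3, CH2Cl2/H2O, 0 °C
Reagents that add atoms: none
Why: The buffered TEMPO/hypochlorite (Anelli) oxidation of a secondary alcohol removes the helper carbinol centre, and C1 and C5 cannot epimerise because only the cis-fused bicycle is possible.

**Step 4**
Reactants: 9 (1R,5S)-5-(propan-2-yl)bicyclo[3.1.0]hexan-2-one
Product: 10 (1S,5S)-4-methylidene-1-(propan-2-yl)bicyclo[3.1.0]hexane (sabinene)
Conditions: Ph3PCH3Br, KOtBu, THF, 0 °C to rt; pentane extraction, distillation
Reagents that add atoms: methyltriphenylphosphonium bromide, C[P+](c1ccccc1)(c1ccccc1)c1ccccc1.[Br-]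
Why: Wittig methylenation of an unhindered five-ring ketone installs the last carbon and the alkene that serves as proton acceptor in step 8, and no stereocentre is touched.

**Step 5**
Reactants: 11 4-iodophenol; 12 prenyl bromide (1-bromo-3-methylbut-2-ene, 2.2 equiv)
Product: 13 4-iodo-2,6-bis(3-methylbut-2-en-1-yl)phenol
Conditions: KOH, H2O, rt
Reagents that add atoms: none
Why: In water the phenoxide oxygen is shielded by hydrogen bonds, so the allylic bromide is taken up by the two free ortho carbons (ortho C-alkylation of a p-halophenoxide), SN2 attack at the primary carbon keeps the prenyl connectivity, and the para position is blocked by iodine.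

**Step 6**
Reactants: 13 4-iodo-2,6-bis(3-methylbut-2-en-1-yl)phenol
Product: 14 tert-butyl[4-iodo-2,6-bis(3-methylbut-2-en-1-yl)phenoxy]dimethylsilane
Conditions: TBSCl, imidazole, DMF, 40 °C
Reagents that add atoms: tert-butyldimethylsilyl chloride, CC(C)(C)[Si](C)(C)Cl
Why: Imidazole-mediated silylation masks the acidic OH for the lithiation and later prevents acid-induced cyclisation of the phenol onto a prenyl group.

**Step 7**
Reactants: 14 tert-butyl[4-iodo-2,6-bis(3-methylbut-2-en-1-yl)phenoxy]dimethylsilane
Product: 16 4-[(tert-butyldimethylsilyl)oxy]-3,5-bis(3-methylbut-2-en-1-yl)benzoic acid, via aryllithium 15 (not isolated)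
Conditions: n-BuLi, THF, −78 °C; CO2, −78 to 0 °C; 1 M HCl, 0 °C
Reagents that add atoms: carbon dioxide, O=C=O
Why: Iodine–lithium exchange at −78 °C is much faster than deprotonation of the benzylic/allylic CH2 groups, and carboxylation of 15 with CO2 gives the acid after a cold acidification that the aryl silyl ether survives.

**Step 8**
Reactants: 10 (1S,5S)-sabinene (1.5 equiv, added slowly); 16 4-[(tert-butyldimethylsilyl)oxy]-3,5-bis(3-methylbut-2-en-1-yl)benzoic acid
Product: 18 (1R)-4-methyl-1-(propan-2-yl)cyclohex-3-en-1-yl 4-[(tert-butyldimethylsilyl)oxy]-3,5-bis(3-methylbut-2-en-1-yl)benzoate, via sabinyl cation 17 (not isolated)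
Conditions: CSA (5 mol %), 4 Å MS, toluene/CH2Cl2 4:1 (1 M in 16), −20 to 0 °C; Et3N quench
Reagents that add atoms: none
Why: CSA protonates the exocyclic methylidene carbon of 10 (Markovnikov) to the tertiary cyclopropylcarbinyl cation 17, whose charge is shared with the fully substituted bridgehead C1 through the C1–C5 bond. The carbonyl oxygen of 16 attacks C1 from the side opposite to C5 while the C1–C5 bond breaks and becomes the C4=C5 π bond, a cyclopropylcarbinyl-to-homoallyl opening whose closest known relatives are the acid-catalysed hydration and acetolysis of sabinene and α-thujene to terpinen-4-ol and its esters. The cyclohexene is closed not by a cyclisation mode but by ring expansion: scission of the zero-atom bridge fuses the three- and five-membered rings into their six-membered perimeter C1–C2–C3–C4=C5–C6, and release of the cyclopropane strain makes the addition irreversible for a catalyst too weak to re-ionise the tertiary ester. The single new stereocentre is the former C1 and is controlled by the substrate: backside displacement (inversion) turns (1S) in 10 into (R) at the acyloxy carbon, and the low-polarity medium, the low temperature and the high concentration of 16 are chosen so that capture takes place on the bridged cation and not on an opened, achiral terpinen-4-yl cation. Bond selectivity (C1–C5 and not C5–C6) follows from tertiary against primary cationic character, and the skeleton itself fixes the alkene as the trisubstituted C(CH3)=CH isomer. Chemoselectivity rests on the far higher basicity of a cyclopropyl-conjugated 1,1-disubstituted alkene compared with the prenyl groups, whose cyclisation onto oxygen is also blocked by the silyl ether.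

**Step 9**
Reactants: 18 silyl-protected ester
Product: 19 (1R)-4-methyl-1-(propan-2-yl)cyclohex-3-en-1-yl 4-hydroxy-3,5-bis(3-methylbut-2-en-1-yl)benzoate (target)
Conditions: TBAF, AcOH (1.1 equiv each), THF, 0 °C
Reagents that add atoms: none
Why: Buffered fluoride desilylation cleaves the aryl silyl ether under conditions to which the hindered tertiary benzoate, the three alkenes and the stereocentre are inert.

**Compound list**

1 | 2,3-dimethylbut-1-ene | C=C(C)C(C)C | starting material
2 | (R)-epichlorohydrin | ClC[C@H]1CO1 | starting material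
3 | 2-isopropylallyllithium | [Li]CC(=C)C(C)C | intermediate
4 | 2-isopropylallylmagnesium bromide | Br[Mg]CC(=C)C(C)C | intermediate
5 | (2R)-1-chloro-6-methyl-5-methylideneheptan-2-ol | ClC[C@H](O)CCC(=C)C(C)C | intermediate
6 | (R)-2-(4-methyl-3-methylidenepentyl)oxirane | CC(C)C(=C)CC[C@@H]1CO1 | intermediate
7 | trans-lithiated epoxide (Li on the epoxide CH, trans to the chain) | CC(C)C(=C)CC[C@@H]1[C@@H]([Li])O1 | intermediate
8 | (1R,2R,5S)-5-(propan-2-yl)bicyclo[3.1.0]hexan-2-ol | O[C@@H]1CC[C@@]2(C(C)C)C[C@@H]12 | intermediate
9 | (1R,5S)-5-(propan-2-yl)bicyclo[3.1.0]hexan-2-one | O=C1CC[C@@]2(C(C)C)C[C@@H]12 | intermediate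
10 | (1S,5S)-4-methylidene-1-(propan-2-yl)bicyclo[3.1.0]hexane (sabinene) | C=C1CC[C@@]2(C(C)C)C[C@@H]12 | intermediate
11 | 4-iodophenol | Oc1ccc(I)cc1 | starting material
12 | prenyl bromide | CC(C)=CCBr | starting material
13 | 4-iodo-2,6-bis(3-methylbut-2-en-1-yl)phenol | CC(C)=CCc1cc(I)cc(CC=C(C)C)c1O | intermediate
14 | tert-butyl[4-iodo-2,6-bis(3-methylbut-2-en-1-yl)phenoxy]dimethylsilane | CC(C)=CCc1cc(I)cc(CC=C(C)C)c1O[Si](C)(C)C(C)(C)C | intermediate
15 | 4-silyloxy-3,5-diprenylphenyllithium | [Li]c1cc(CC=C(C)C)c(O[Si](C)(C)C(C)(C)C)c(CC=C(C)C)c1 | intermediate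
16 | 4-[(tert-butyldimethylsilyl)oxy]-3,5-bis(3-methylbut-2-en-1-yl)benzoic acid | CC(C)=CCc1cc(C(=O)O)cc(CC=C(C)C)c1O[Si](C)(C)C(C)(C)C | intermediate
17 | sabinyl cation (C4 cation of the intact bicycle) | C[C+]1CC[C@@]2(C(C)C)C[C@@H]12 | intermediate
18 | (1R)-4-methyl-1-(propan-2-yl)cyclohex-3-en-1-yl 4-[(tert-butyldimethylsilyl)oxy]-3,5-bis(3-methylbut-2-en-1-yl)benzoate | CC(C)=CCc1cc(C(=O)O[C@@]2(C(C)C)CC=C(C)CC2)cc(CC=C(C)C)c1O[Si](C)(C)C(C)(C)C | intermediate
19 | (1R)-4-methyl-1-(propan-2-yl)cyclohex-3-en-1-yl 4-hydroxy-3,5-bis(3-methylbut-2-en-1-yl)benzoate | CC(C)=CCc1cc(C(=O)O[C@@]2(C(C)C)CC=C(C)CC2)cc(CC=C(C)C)c1O | target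

Total step count: 9. Longest linear sequence: 6 (steps 1, 2, 3, 4, 8, 9).

**Steps most likely to fail**

**Step 8.** Proton loss or a hydride shift in the cation may outrun capture by the bulky, weakly nucleophilic acid. Capture through a fully opened, achiral cation would also erode the enantiomeric purity.
- The fallback sets out from 10 and 16 and comes back at 18. It separates the two tasks of the step.
- 10 would be opened with water, present in very large excess (0.5 M H2SO4, aqueous acetone, 0 °C to rt). This is the known hydration of sabinene. It still closes the cyclohexene by the same bond scission and should give (R)-terpinen-4-ol F1, whose enantiomeric purity can be assayed at this stage.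
- 16 would be converted with carbonyldiimidazole (THF, rt) into the acyl imidazolide F2.
- The lithium alkoxide of F1 (n-BuLi, THF, −78 to 0 °C) would be acylated with F2 to give 18.

**Step 1.** The allylic metalation may be incomplete or unselective. Direct displacement of chloride instead of epoxide opening would erode the enantiomeric purity.
- The fallback sets out from 2 and comes back at 6, which would then be isolated and treated with LTMP as in step 2.
- 3-Methylbutan-2-one would be condensed with N,N-dimethylhydrazine to 3-methylbutan-2-one N,N-dimethylhydrazone F3.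
- Deprotonation at the methyl group (LDA, THF, 0 °C) and addition of 2 should open the epoxide at its CH2 terminus. The alkoxide then closes onto the CH2Cl carbon to give the (R)-epoxy hydrazone F4.
- Cu(OAc)2 in aqueous THF would free (R)-4-methyl-1-(oxiran-2-yl)pentan-3-one F5.
- Wittig methylenation of the ketone gives 6.

**Step 5.** O-alkylation and under- or over-alkylation compete with the double ortho C-alkylation.
- The fallback sets out from 11 and comes back at 13. It delivers each prenyl group by a [3,3] shift.
- 11 would be O-alkylated with 3-chloro-3-methylbut-1-yne (CuCl2 cat., DBU, MeCN, 0 °C) to 1-iodo-4-[(2-methylbut-3-yn-2-yl)oxy]benzene F6.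
- F6 would be semi-hydrogenated over Lindlar catalyst to 1-iodo-4-[(2-methylbut-3-en-2-yl)oxy]benzene F7.
- F7 would be heated (N,N-diethylaniline, about 130 °C), so that an aromatic Claisen rearrangement gives 4-iodo-2-(3-methylbut-2-en-1-yl)phenol F8.
- Repeating the three operations, through the propargyl ether F9 and the 1,1-dimethylallyl ether F10, gives 13.

**Further compounds**

F1 | step 8 | (R)-terpinen-4-ol, (1R)-4-methyl-1-(propan-2-yl)cyclohex-3-en-1-ol | O[C@@]1(C(C)C)CC=C(C)CC1
F2 | step 8 | 1-{4-[(tert-butyldimethylsilyl)oxy]-3,5-bis(3-methylbut-2-en-1-yl)benzoyl}imidazole | CC(C)=CCc1cc(C(=O)n2ccnc2)cc(CC=C(C)C)c1O[Si](C)(C)C(C)(C)C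
F3 | step 1 | 3-methylbutan-2-one N,N-dimethylhydrazone | CC(C)C(C)=NN(C)C
F4 | step 1 | (R)-4-methyl-1-(oxiran-2-yl)pentan-3-one N,N-dimethylhydrazone | CC(C)C(CC[C@@H]1CO1)=NN(C)C
F5 | step 1 | (R)-4-methyl-1-(oxiran-2-yl)pentan-3-one | CC(C)C(=O)CC[C@@H]1CO1
F6 | step 5 | 1-iodo-4-[(2-methylbut-3-yn-2-yl)oxy]benzene | C#CC(C)(C)Oc1ccc(I)cc1
F7 | step 5 | 1-iodo-4-[(2-methylbut-3-en-2-yl)oxy]benzene | C=CC(C)(C)Oc1ccc(I)cc1
F8 | step 5 | 4-iodo-2-(3-methylbut-2-en-1-yl)phenol | CC(C)=CCc1cc(I)ccc1O
F9 | step 5 | 4-iodo-2-(3-methylbut-2-en-1-yl)-1-[(2-methylbut-3-yn-2-yl)oxy]benzene | C#CC(C)(C)Oc1ccc(I)cc1CC=C(C)C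
F10 | step 5 | 4-iodo-2-(3-methylbut-2-en-1-yl)-1-[(2-methylbut-3-en-2-yl)oxy]benzene | C=CC(C)(C)Oc1ccc(I)cc1CC=C(C)C
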